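**Strategy.** Ring C is cut at C3–C4 and O1–C8a. These bonds join a 1,3-dielectrophile, the ortho-bromobenzyl bromide of ring A (C4 on C4a, bromine on C8a), to a 1,3-C,O-dinucleophile, the enolate of a 2-alkoxy-1-arylethanone that already holds O1, C2 with ring B, and C3 with its oxygen. One pot joins them: enolate C-benzylation makes C3–C4, then CuI-catalysed enolate O-arylation makes O1–C8a, giving a 4H-chromene whose C2=C3 enol ether is the masked flavan-3-one. The feature exploited is the ortho placement of C4 and O1 on ring A opposite the O1–C2–C3 enol. Unmasking and a dynamic-kinetic asymmetric reduction set the cis (2R,3R) pair before esterification and hydrogenolysis.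

Key step: step 6

Assumptions: RuCl(p-cymene)[(R,R)-TsDPEN] is taken to reduce the (2R)-ketone to the 3R carbinol; should the sense prove opposite, RuCl(p-cymene)[(S,S)-TsDPEN] is used in step 8 and nothing else changes. Compounds 1, 5, 12 and Bu3SnCH2OCH2OMe are taken as purchasable.

Step 1
Reactants: 1 1,3-bis(benzyloxy)-5-bromobenzene
Product: 2 2,4-bis(benzyloxy)-6-bromobenzaldehyde
Conditions: POCl3, DMF, 0 → 70 °C; then H2O, 0 °C
Reagents that add atoms: N,N-dimethylformamide, CN(C)C=O; water, O
Why: Vilsmeier–Haack formylation should go to the position para to one benzyloxy group and ortho to the other, next to bromine, rather than to the more hindered position between the two benzyloxy groups; any minor isomer is removed by crystallisation.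

Step 2
Reactants: 2 2,4-bis(benzyloxy)-6-bromobenzaldehyde
Product: 3 [2,4-bis(benzyloxy)-6-bromophenyl]methanol
Conditions: NaBH4, THF/MeOH, 0 °C
Reagents that add atoms: none
Why: Borohydride reduction of an aryl aldehyde leaves the aryl bromide and the benzyl ethers untouched.

Step 3
Reactants: 3 [2,4-bis(benzyloxy)-6-bromophenyl]methanol
Product: 4 1,5-bis(benzyloxy)-3-bromo-2-(bromomethyl)benzene
Conditions: PBr3, Et2O, 0 °C; crude product used at once
Reagents that add atoms: phosphorus tribromide, BrP(Br)Br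
Why: Conversion of an electron-rich benzylic alcohol into the bromide with PBr3 is fast at 0 °C, and the reactive bromide is carried forward without chromatography.

Step 4
Reactants: 5 3,4,5-tris(benzyloxy)benzoic acid
Product: 6 3,4,5-tris(benzyloxy)-N-methoxy-N-methylbenzamide
Conditions: MeNHOMe·HCl, EDC·HCl, Et3N, DMAP (cat.), CH2Cl2, 0 °C → rt
Reagents that add atoms: N,O-dimethylhydroxylamine hydrochloride, CNOC.Cl
Why: Carbodiimide amidation gives the Weinreb amide needed for a clean single addition in step 5.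

Step 5
Reactants: 6 3,4,5-tris(benzyloxy)-N-methoxy-N-methylbenzamide
Product: 7 2-(methoxymethoxy)-1-[3,4,5-tris(benzyloxy)phenyl]ethan-1-one
Conditions: Bu3SnCH2OCH2OMe, n-BuLi, THF, −78 °C; then 6, −78 °C; aq. NH4Cl
Reagents that add atoms: tributyl[(methoxymethoxy)methyl]stannane, CCCC[Sn](CCCC)(CCCC)COCOC
Why: Tin–lithium exchange gives the alkoxymethyllithium, which adds once to the Weinreb amide because the chelated tetrahedral adduct holds until work-up (Weinreb ketone synthesis).

Step 6
Reactants: 7 2-(methoxymethoxy)-1-[3,4,5-tris(benzyloxy)phenyl]ethan-1-one; 4 1,5-bis(benzyloxy)-3-bromo-2-(bromomethyl)benzene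
Product: 9 5,7-bis(benzyloxy)-3-(methoxymethoxy)-2-[3,4,5-tris(benzyloxy)phenyl]-4H-chromene, via C-benzylated ketone 8 (not isolated)
Conditions: LiN(SiMe3)2, THF, −78 °C; 4, −78 → 0 °C; then CuI (10 mol %), 1,10-phenanthroline (20 mol %), NaOt-Bu, toluene, 100 °C, one pot
Reagents that add atoms: none
Why: The lithium enolate of 7 should be C-alkylated in an SN2 step by the benzylic bromide of 4 (the aryl bromide is inert without copper), which makes C3–C4 and gives 8; NaOt-Bu then re-forms the enolate of 8, CuI/1,10-phenanthroline inserts into the C8a–Br bond, and reductive elimination from the copper enolate makes O1–C8a (Ullmann-type enolate O-arylation). The closest known reactions are the CuI-catalysed domino C-benzylation/O-arylation of 2-bromobenzyl bromides with 1,3-dicarbonyl compounds to 4H-chromenes and the CuI-catalysed closure of 2-haloaryl ketones to benzofurans. Ring C closes as a six-membered ring by attack of the enolate oxygen on the aryl carbon (6-exo at copper); the carbon end of the enolate could only give a four-membered ring, so O-arylation is the sole closure. No stereocentre survives the step, because C3 of 8 is flattened into the C2=C3 enol ether, and C2 and C3 are set together in step 8. The selectivities needed are C- over O-alkylation and mono-alkylation, secured by the chelated lithium enolate in THF and the single CH2 of 7, and closure through the ketone oxygen only, secured by the MOM ether on the C3 oxygen, which unlike an acyl or silyl group cannot migrate and so cannot open a five-membered closure.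

Step 7
Reactants: 9 5,7-bis(benzyloxy)-3-(methoxymethoxy)-2-[3,4,5-tris(benzyloxy)phenyl]-4H-chromene
Product: 10 5,7-bis(benzyloxy)-2-[3,4,5-tris(benzyloxy)phenyl]chroman-3-one (racemic)
Conditions: Me2BBr, CH2Cl2, −78 °C; then aq. NaHCO3/THF, 0 °C
Reagents that add atoms: none
Why: Lewis-acid cleavage of the MOM acetal at its methoxy oxygen should release the C3 oxygen without protonation at carbon, and the ketone then forms by tautomerisation; benzyl ethers are stable to Me2BBr at −78 °C.

Step 8
Reactants: 10 5,7-bis(benzyloxy)-2-[3,4,5-tris(benzyloxy)phenyl]chroman-3-one (racemic)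
Product: 11 (2R,3R)-5,7-bis(benzyloxy)-2-[3,4,5-tris(benzyloxy)phenyl]chroman-3-ol
Conditions: RuCl(p-cymene)[(R,R)-TsDPEN] (2 mol %), HCO2H/Et3N (5:2), CH2Cl2, 30 °C
Reagents that add atoms: none
Why: Noyori asymmetric transfer hydrogenation under dynamic kinetic resolution: C2 (alpha to the ketone, benzylic and aryloxy-substituted) should epimerise quickly through the enol in the amine medium, the catalyst should select the (2R)-ketone and so fix C2 and the absolute sense, and hydride should add to C3 anti to the pseudo-equatorial ring B aryl group to give the cis alcohol.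

Step 9
Reactants: 12 methyl 3,4-dihydroxy-5-methoxybenzoate
Product: 13 methyl 3,4-bis(benzyloxy)-5-methoxybenzoate
Conditions: BnBr, K2CO3, DMF, 60 °C
Reagents that add atoms: benzyl bromide, BrCc1ccccc1
Why: Williamson O-benzylation of both phenols proceeds cleanly and leaves the methyl ether in place.

Step 10
Reactants: 13 methyl 3,4-bis(benzyloxy)-5-methoxybenzoate
Product: 14 3,4-bis(benzyloxy)-5-methoxybenzoic acid
Conditions: LiOH, THF/MeOH/H2O, 50 °C; then aq. HCl
Reagents that add atoms: lithium hydroxide, [Li+].[OH-]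
Why: Saponification of the methyl ester gives the acid without touching the aryl ethers.

Step 11
Reactants: 11 (2R,3R)-5,7-bis(benzyloxy)-2-[3,4,5-tris(benzyloxy)phenyl]chroman-3-ol; 14 3,4-bis(benzyloxy)-5-methoxybenzoic acid
Product: 15 (2R,3R)-5,7-bis(benzyloxy)-2-[3,4,5-tris(benzyloxy)phenyl]chroman-3-yl 3,4-bis(benzyloxy)-5-methoxybenzoate
Conditions: EDC·HCl, DMAP, CH2Cl2, rt
Reagents that add atoms: none
Why: Steglich esterification acylates the axial C3 hydroxyl at oxygen, so neither stereocentre is touched.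

Step 12
Reactants: 15 (2R,3R)-5,7-bis(benzyloxy)-2-[3,4,5-tris(benzyloxy)phenyl]chroman-3-yl 3,4-bis(benzyloxy)-5-methoxybenzoate
Product: 16 (−)-epigallocatechin 3-(3-methyl-gallate)
Conditions: H2 (1 atm), Pd(OH)2/C, THF/MeOH, rt
Reagents that add atoms: none
Why: Neutral hydrogenolysis should remove all seven benzyl ethers while the ester, the methyl ether and the O1–C2 bond remain, and C2 is not epimerised under these conditions.

**Compound list**

1 | 1,3-bis(benzyloxy)-5-bromobenzene | Brc1cc(OCc2ccccc2)cc(OCc2ccccc2)c1 | starting material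
2 | 2,4-bis(benzyloxy)-6-bromobenzaldehyde | O=Cc1c(Br)cc(OCc2ccccc2)cc1OCc1ccccc1 | intermediate
3 | [2,4-bis(benzyloxy)-6-bromophenyl]methanol | OCc1c(Br)cc(OCc2ccccc2)cc1OCc1ccccc1 | intermediate
4 | 1,5-bis(benzyloxy)-3-bromo-2-(bromomethyl)benzene | BrCc1c(Br)cc(OCc2ccccc2)cc1OCc1ccccc1 | intermediate
5 | 3,4,5-tris(benzyloxy)benzoic acid | OC(=O)c1cc(OCc2ccccc2)c(OCc2ccccc2)c(OCc2ccccc2)c1 | starting material
6 | 3,4,5-tris(benzyloxy)-N-methoxy-N-methylbenzamide | CON(C)C(=O)c1cc(OCc2ccccc2)c(OCc2ccccc2)c(OCc2ccccc2)c1 | intermediate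
7 | 2-(methoxymethoxy)-1-[3,4,5-tris(benzyloxy)phenyl]ethan-1-one | COCOCC(=O)c1cc(OCc2ccccc2)c(OCc2ccccc2)c(OCc2ccccc2)c1 | intermediate
8 | 3-[2,4-bis(benzyloxy)-6-bromophenyl]-2-(methoxymethoxy)-1-[3,4,5-tris(benzyloxy)phenyl]propan-1-one (racemic) | COCOC(Cc1c(Br)cc(OCc2ccccc2)cc1OCc1ccccc1)C(=O)c1cc(OCc2ccccc2)c(OCc2ccccc2)c(OCc2ccccc2)c1 | intermediate
9 | 5,7-bis(benzyloxy)-3-(methoxymethoxy)-2-[3,4,5-tris(benzyloxy)phenyl]-4H-chromene | COCOC1=C(c2cc(OCc3ccccc3)c(OCc3ccccc3)c(OCc3ccccc3)c2)Oc2cc(OCc3ccccc3)cc(OCc3ccccc3)c2C1 | intermediate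
10 | 5,7-bis(benzyloxy)-2-[3,4,5-tris(benzyloxy)phenyl]chroman-3-one (racemic) | O=C1Cc2c(OCc3ccccc3)cc(OCc3ccccc3)cc2OC1c1cc(OCc2ccccc2)c(OCc2ccccc2)c(OCc2ccccc2)c1 | intermediate
11 | (2R,3R)-5,7-bis(benzyloxy)-2-[3,4,5-tris(benzyloxy)phenyl]chroman-3-ol | O[C@@H]1Cc2c(OCc3ccccc3)cc(OCc3ccccc3)cc2O[C@@H]1c1cc(OCc2ccccc2)c(OCc2ccccc2)c(OCc2ccccc2)c1 | intermediate
12 | methyl 3,4-dihydroxy-5-methoxybenzoate | COC(=O)c1cc(O)c(O)c(OC)c1 | starting material
13 | methyl 3,4-bis(benzyloxy)-5-methoxybenzoate | COC(=O)c1cc(OC)c(OCc2ccccc2)c(OCc2ccccc2)c1 | intermediate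
14 | 3,4-bis(benzyloxy)-5-methoxybenzoic acid | COc1cc(C(=O)O)cc(OCc2ccccc2)c1OCc1ccccc1 | intermediate
15 | (2R,3R)-5,7-bis(benzyloxy)-2-[3,4,5-tris(benzyloxy)phenyl]chroman-3-yl 3,4-bis(benzyloxy)-5-methoxybenzoate | COc1cc(C(=O)O[C@@H]2Cc3c(OCc4ccccc4)cc(OCc4ccccc4)cc3O[C@@H]2c2cc(OCc3ccccc3)c(OCc3ccccc3)c(OCc3ccccc3)c2)cc(OCc2ccccc2)c1OCc1ccccc1 | intermediate
16 | (−)-epigallocatechin 3-(3-methyl-gallate) | COc1cc(C(=O)O[C@@H]2Cc3c(O)cc(O)cc3O[C@@H]2c2cc(O)c(O)c(O)c2)cc(O)c1O | target

**Count.** Total: 12 steps. Longest linear sequence: 8 steps (steps 1, 2, 3, 6, 7, 8, 11, 12).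

**Steps most likely to fail**

Step 6. The copper-mediated O-arylation of the hindered, fully substituted enolate of 8 may be slow, so that protodebromination or enolate decomposition takes over. The fallback sets out from 7 and 4 and returns at 10. The alkylation stage is run alone and 8 is isolated. NaBH4 (THF/MeOH, 0 °C) should reduce the ketone to the secondary alcohol F1 as a mixture of diastereomers. Intramolecular Ullmann etherification of the more nucleophilic alkoxide (CuI, 1,10-phenanthroline, Cs2CO3, toluene, 110 °C) should close ring C to the flavan MOM ether F2. HCl in MeOH (40 °C) should remove the now ordinary MOM ether to give the flavan-3-ol F3 as a mixture of stereoisomers. Dess–Martin periodinane (CH2Cl2, rt) should oxidise F3 to 10, where the stereochemistry is set as planned.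

Step 8. Epimerisation at C2 may be slower than reduction, or catalyst control may be weak, which would erode the enantiomeric purity or give the trans alcohol. The fallback sets out from 10 and returns at 11. LiBH(s-Bu)3 (THF, −78 °C) should deliver hydride anti to the ring B aryl group and give the racemic cis alcohol F7. The enantiomers are separated by preparative chromatography on a chiral stationary phase (amylose tris(3,5-dimethylphenylcarbamate)), which gives 11. The (2S,3S) enantiomer is oxidised back to 10 with Dess–Martin periodinane and recycled.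

Step 7. The electron-rich enol ether may be protonated at C3 by adventitious acid, opening ring C at the O1–C2 acetal stage, or the chromene may decompose under the Lewis acid. The fallback sets out from 6 and returns at 10. It uses a fluoride-labile group in place of MOM. Bu3SnCH2OCH2OCH2CH2SiMe3 and n-BuLi (THF, −78 °C) followed by 6 should give the SEM ketone F4. The conditions of step 6 with 4 should give, through the C-benzylated SEM ketone F5, the SEM enol ether F6. Bu4NF (THF, 0 °C → rt, then AcOH) should fragment the SEM group to the enolate under non-acidic conditions and give 10.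

**Further compounds**

F1 | step 6 | 3-[2,4-bis(benzyloxy)-6-bromophenyl]-2-(methoxymethoxy)-1-[3,4,5-tris(benzyloxy)phenyl]propan-1-ol (mixture of diastereomers) | COCOC(Cc1c(Br)cc(OCc2ccccc2)cc1OCc1ccccc1)C(O)c1cc(OCc2ccccc2)c(OCc2ccccc2)c(OCc2ccccc2)c1
F2 | step 6 | 5,7-bis(benzyloxy)-3-(methoxymethoxy)-2-[3,4,5-tris(benzyloxy)phenyl]chromane (mixture of stereoisomers) | COCOC1Cc2c(OCc3ccccc3)cc(OCc3ccccc3)cc2OC1c1cc(OCc2ccccc2)c(OCc2ccccc2)c(OCc2ccccc2)c1
F3 | step 6 | 5,7-bis(benzyloxy)-2-[3,4,5-tris(benzyloxy)phenyl]chroman-3-ol (mixture of stereoisomers) | OC1Cc2c(OCc3ccccc3)cc(OCc3ccccc3)cc2OC1c1cc(OCc2ccccc2)c(OCc2ccccc2)c(OCc2ccccc2)c1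
F4 | step 7 | 1-[3,4,5-tris(benzyloxy)phenyl]-2-{[2-(trimethylsilyl)ethoxy]methoxy}ethan-1-one | C[Si](C)(C)CCOCOCC(=O)c1cc(OCc2ccccc2)c(OCc2ccccc2)c(OCc2ccccc2)c1
F5 | step 7 | 3-[2,4-bis(benzyloxy)-6-bromophenyl]-1-[3,4,5-tris(benzyloxy)phenyl]-2-{[2-(trimethylsilyl)ethoxy]methoxy}propan-1-one (racemic) | C[Si](C)(C)CCOCOC(Cc1c(Br)cc(OCc2ccccc2)cc1OCc1ccccc1)C(=O)c1cc(OCc2ccccc2)c(OCc2ccccc2)c(OCc2ccccc2)c1
F6 | step 7 | 5,7-bis(benzyloxy)-2-[3,4,5-tris(benzyloxy)phenyl]-3-{[2-(trimethylsilyl)ethoxy]methoxy}-4H-chromene | C[Si](C)(C)CCOCOC1=C(c2cc(OCc3ccccc3)c(OCc3ccccc3)c(OCc3ccccc3)c2)Oc2cc(OCc3ccccc3)cc(OCc3ccccc3)c2C1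
F7 | step 8 | racemic cis-5,7-bis(benzyloxy)-2-[3,4,5-tris(benzyloxy)phenyl]chroman-3-ol, the (2R,3R) and (2S,3S) enantiomers in equal parts | O[C@@H]1Cc2c(OCc3ccccc3)cc(OCc3ccccc3)cc2O[C@@H]1c1cc(OCc2ccccc2)c(OCc2ccccc2)c(OCc2ccccc2)c1.O[C@H]1Cc2c(OCc3ccccc3)cc(OCc3ccccc3)cc2O[C@H]1c1cc(OCc2ccccc2)c(OCc2ccccc2)c(OCc2ccccc2)c1
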